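The numbers in the tables were computed on assumed constants; noise was put on by code.

The target is asked as a concentration at the end of the run, with the partner charge held at 9.90 mM and the starting material charge stepped from 0.012 M to 0.20 M.

| flask | starting material | partner | remark | time |
|---|---|---|---|---|
| beta | 0.013 M | 9.9 mM | run made earlier |  |
| eta | 0.049 M | 9.9 mM | run made earlier |  |
| gamma | 0.17 M | 9.9 mM | run made earlier |  |
| west | 0.012 M | 9.90 mM |  | 15 h |
| east | 0.020 M | 9.90 mM |  | 15 h |
| south-west | 0.040 M | 9.90 mM |  | 15 h |
| north-east | 0.080 M | 9.90 mM |  | 15 h |
| south-east | 0.20 M | 9.90 mM |  | 15 h |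

| beta: time / h | beta: target / % | eta: time / h | eta: target / % | gamma: time / h | gamma: target / % |
|---|---|---|---|---|---|
| 1.00 | 7 | 2.00 | 7 | 1.00 | 3 |
| 2.50 | 23 | 4.00 | 10 | 2.50 | 1 |
| 5.00 | 36 | 6.00 | 12 | 5.00 | 2 |
| 8.00 | 40 | 8.00 | 9 | 8.00 | 2 |

(readings scatter by 1.5 percentage points)

- "hardly changes" means that all values lie within two and a half points (for a concentration: within two and a half percent of the largest)

1. [target] at the end for west, east, south-west, north-east, south-east, in this order
2. the course of these numbers from the first flask to the last (rises all the way / rises, then falls / hardly changes / falls, then rises / falls all the way)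

The first setting is the starting material charge. The reckoning here supposes a pseudo-first-order loss of target, with the charge c frozen at its starting value. The eta run supplies the size of this loss, since its target goes from 12% at 6.00 h to 9% at 8.00 h. The logarithm of that ratio, divided by the interval and by the eta charge, gives κ = 8.15 × 10⁻⁴ M⁻¹ s⁻¹, the loss constant, meaning the fractional fall of target per second per molar of starting material charged. This is a rough reading, because the fall of 3 percentage points stands against a scatter of 1.5 points per reading. By hand, κc is 0.0352 h⁻¹ in west and 0.587 h⁻¹ in south-east, so this reckoning has target lost faster in south-east than in west.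

The second setting is the time. The beta run has nearly levelled at 40% by 8.00 h, which is a plateau reading of 5.20 mM, and the run to 15 h leaves a further 7.00 h of loss. Multiplying the plateau by exp(−κc) over that interval gives this reckoning 4.06 mM in west, 1.00 mM in north-east and 0.0853 mM in south-east, falling at each step.

The forecast differs from this reckoning. It prints 0.00495 M for west and the same 0.00495 M for south-east, with the course hardly changes, and it reads the falling percentages as “mostly dilution against a fixed ceiling”.

The flasks give 0.00553 M, 0.00569 M, 0.00371 M, 0.00128 M and 1.43 × 10⁻⁴ M, and the course is rises, then falls, turning at a charge of 0.016 M.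

    2 second intermediate → homo product (k = 0.410 M⁻¹ s⁻¹)
    open intermediate + second intermediate → target (k = 0.300 M⁻¹ s⁻¹)
    starting material + target → side product (k = 0.00110 M⁻¹ s⁻¹)
    partner → second intermediate (k = 8.30 × 10⁻⁵ s⁻¹)
    starting material ⇌ open intermediate (K = 0.370, k = 3.00 × 10⁻⁴ s⁻¹)

In south-east, removing the turning of starting material + target into side product lifts the end value from 1.43 × 10⁻⁴ M to 0.00976 M, and removing the way back from open intermediate to starting material lifts it to 0.00852 M, so the low south-east value is owed in part to these two together. For south-east, κ gave 0.0853 mM against the 1.43 × 10⁻⁴ M found. For north-east, κ gave 1.00 mM, and that flask holds 0.00128 M of target, with starting material at 56.5% of its charge.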